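The constants used here are those of an exercise, and the outcome is calculated.

I build the flask one step at a time.

in all of them: substrate 0.050 M; partner 0.0600 M; rival reagent 0.0250 M; time 30 h
- Monday's: temperature 25 °C
- Saturday's: temperature 65 °C
- Sunday's: temperature 45 °C

- the best flask by share of target in all that became target or side product A or over-reaction product or side product B; "all alike" if 1.5 percentage points covers them all (Monday's / Saturday's / Sunday's / all alike)
- share of target in all that became target or side product A or over-reaction product or side product B, Monday's
- share of target in all that became target or side product A or over-reaction product or side product B, Saturday's
- share of target in all that became target or side product A or over-reaction product or side product B, Sunday's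

- in percentages every species weighs as the substrate in it: one side product B counts as two
- at 25 °C the constants are as listed, elsewhere as the activation energies make them

    substrate + partner → target (k1 = 0.28 /M/h, Ea1 = 58.0 kJ/mol)
    substrate + rival reagent → side product A (k2 = 0.81 /M/h, Ea2 = 60.0 kJ/mol)
    rival reagent + target → over-reaction product (k3 = 1.7 /M/h, Ea3 = 66.0 kJ/mol)
    substrate + target → side product B (k4 = 0.066 /M/h, Ea4 = 73.0 kJ/mol)
    (constants at 25 °C)

With the main step by itself, substrate and partner give target. Target is then the one product of this step, so its share, the selectivity, is 100% whatever the partner charge. The partner charge, at 1.20 equivalents, exceeds the substrate charge, and that bears on how much substrate can convert, not on the share.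

Now I add the rival reagent attacking substrate. At the start of Monday's, 45.3% of the flow goes to target, and the two activation energies differ by 2.00 kJ/mol. But that share belongs to the first moment, and following what is made gets hard from here, so I count what is left instead.

Next the rival reagent also attacks target, giving over-reaction product. This looks like a new loss, but in the count it is the same debt: one rival molecule takes one substrate's weight, as side product A or as over-reaction product. So once substrate and rival reagent both stand at zero, the rival has claimed 50.0% of the substrate charged. I call 50.0% the remainder: the part of the substrate that the rival charge leaves, one minus rival charge over substrate charge.

Last comes substrate plus target to side product B, which weighs double. It draws on the remainder, so in a finished flask target plus side product B equals the remainder. This step speeds up 33 times from the coldest to the hottest flask, against 18 times for the rival's attack on substrate. My hand stops here: I commit to a target share below 50.0% in a finished flask, and I have no figure for how far below, nor for a flask still running.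

The forecast gives 35.6% for Monday's, 36% for Saturday's and 35.5% for Sunday's, hence all alike. Its grounds are that “the hotter flasks consume the rival reagent early”, and it calls the verdict “a judgement call rather than a certainty”. Those figures are its own; my reckoning gives a bound and not them.

The simulation gives 35.9% for Monday's, 35.8% for Saturday's and 35.5% for Sunday's, so the answer is all alike, with a spread of 0.40 percentage points against a margin of 1.5 points. The forecast holds.

In Saturday's at 30 h, substrate stands at 0.264% and rival reagent at 0%, and target 35.7% plus side product B 14.0% make 49.7%, close to the remainder. At that time the half-life of target against the step to side product B in Saturday's is 100 d, long against the 30 h of the run. A reading ten times later makes no difference to Saturday's share.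

Now take Saturday's with 0.10 M of partner: substrate and rival charges are unchanged, so the remainder is again 50.0%. That flask ends with substrate 0%, rival reagent 0%, target 40.5% and side product B 9.52%, the last two together 50.0%.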